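**Retrosynthetic overview**
1. Target 19 is the (4→6)-linked dimer of the 2,3-cis-3,4-trans flavan-3,4-diol 17. The interflavan C4–C6 bond is cut last and is made by acid self-condensation of 17 through its C4 quinone methide (upper C4 set trans to 3-OH).
2. 17 ⇐ 16 ⇐ 14: the C4–OH comes from DDQ benzylic oxidation of the (2R,3R)-cis flavan-3-ol. C2 and C3 are set together in one dynamic-kinetic hydrogenation of the racemic flavan-3-one 13.
3. Key disconnection: C3 of ring C is the carbon of nitromethane, used as a masked acyl anion (carbonyl 1,1-dianion). C2–C3 is made by nitroaldol on aldehyde 4; C3–C4 by ring-closing nitronate addition to the aldehyde of 3 inside an oxa-Michael/nitroaldol cascade. Two aldehyde carbons are thus joined through one nucleophilic carbon, and the nitro group is then unmasked to C3=O.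
4. Ring order: rings A and B are bought as benzaldehydes 1 and 4; ring C (the pyran) closes in step 3; the two flavan units are joined last.

Assumption: in step 5 the catalyst is written as the (S)-XylBINAP/(S)-DAIPEN complex; if a test reduction shows the opposite sense, its mirror-image complex is used and nothing else changes. Flavan numbering (O1, C2, C3, C4, C4a, C5–C8, C8a) is used throughout.

**Step 1**
Reactants: 1 2,3,4-trihydroxybenzaldehyde
Product: 3 3,4-bis(benzyloxy)-2-hydroxybenzaldehyde, via 4-O-benzyl ether 2 (not isolated)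
Conditions: BnBr (2.05 equiv), K2CO3 (2.0 equiv), DMF, 0 to 25 °C
Reagents that add atoms: benzyl bromide, BrCc1ccccc1
Why: Williamson ether synthesis in which the 4-OH (para to CHO, most acidic) and then the 3-OH are alkylated while the 2-OH stays locked in its hydrogen bond to the aldehyde, so two equivalents stop at the 3,4-dibenzyl ether.

**Step 2**
Reactants: 4 3,4-bis(benzyloxy)benzaldehyde; 5 nitromethane
Product: 7 (E)-1,2-bis(benzyloxy)-4-(2-nitroethenyl)benzene, via nitroaldol 6 (not isolated)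
Conditions: MeNO2 (5 equiv), NH4OAc (0.3 equiv), AcOH, 100 °C
Reagents that add atoms: none
Why: Henry (nitroaldol) condensation in which the nitronate of nitromethane adds to the aldehyde carbon (C2–C3 bond) and the benzylic nitro alcohol loses water to the conjugated (E)-nitroalkene.

**Step 3 (key step)**
Reactants: 3 3,4-bis(benzyloxy)-2-hydroxybenzaldehyde; 7 (E)-1,2-bis(benzyloxy)-4-(2-nitroethenyl)benzene
Product: 10 rac-7,8-bis(benzyloxy)-2-[3,4-bis(benzyloxy)phenyl]-3-nitro-2H-chromene, via oxa-Michael adduct 8 (not isolated), via 3-nitrochroman-4-ol 9 (not isolated)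
Conditions: DABCO (0.5 equiv), MeCN, 60 °C
Reagents that add atoms: none
Why: Domino oxa-Michael/Henry/E1cB dehydration in which the phenoxide of 3 adds to the aryl-bearing carbon of the nitroalkene (O1–C2), the resulting nitronate (the masked acyl anion of the later C3 ketone) closes ring C onto the aldehyde carbon (C3–C4), and loss of water gives the nitrochromene; C2 is deliberately formed racemic because it is set in step 5.

**Step 4**
Reactants: 10 rac-7,8-bis(benzyloxy)-2-[3,4-bis(benzyloxy)phenyl]-3-nitro-2H-chromene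
Product: 13 rac-7,8-bis(benzyloxy)-2-[3,4-bis(benzyloxy)phenyl]chroman-3-one, via oxime 11 (not isolated), via imine 12 (not isolated)
Conditions: Fe powder (6 equiv), AcOH/H2O 9:1, 80 °C, N2; crude product used directly
Reagents that add atoms: water, O
Why: Reductive Nef-type unmasking in which iron reduces the conjugated nitroalkene through the oxime to the imine, which hydrolyses to the C3 ketone; aryl benzyl ethers and the pyran C–O bond are inert to Fe/AcOH.

**Step 5**
Reactants: 13 rac-7,8-bis(benzyloxy)-2-[3,4-bis(benzyloxy)phenyl]chroman-3-one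
Product: 14 (2R,3R)-7,8-bis(benzyloxy)-2-[3,4-bis(benzyloxy)phenyl]chroman-3-ol (2,3-cis)
Conditions: RuCl2[(S)-xylbinap][(S)-daipen] (0.5 mol %), KOtBu (5 mol %), H2 (10 atm), iPrOH/THF 4:1, 25 °C, degassed
Reagents that add atoms: none
Why: Noyori asymmetric hydrogenation with dynamic kinetic resolution, in which C2 (benzylic, alpha to both C=O and O1) epimerises fast through the enolate, the catalyst reduces the (2R) ketone faster and delivers hydride anti to the equatorial 2-aryl group, setting C2 and C3 together as the 2,3-cis (2R,3R) alcohol; the ruthenium hydride does not touch benzyl ethers.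

**Step 6**
Reactants: 14 (2R,3R)-7,8-bis(benzyloxy)-2-[3,4-bis(benzyloxy)phenyl]chroman-3-ol
Product: 16 (2R,3R,4S)-7,8-bis(benzyloxy)-2-[3,4-bis(benzyloxy)phenyl]chromane-3,4-diol (2,3-cis-3,4-trans), via C4 cation 15 (not isolated)
Conditions: DDQ (1.3 equiv), CH2Cl2/H2O 18:1, 25 °C
Reagents that add atoms: water, O
Why: DDQ benzylic oxidation in which hydride abstraction from C4 (para to the 7-benzyloxy group, ortho to O1) gives cation 15, captured by water on the face trans to the axial 3-OH to give the (4S) alcohol; C2–H is less activated (one para and one meta oxygen only), and a C4 epimer would converge in step 8.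

**Step 7**
Reactants: 16 (2R,3R,4S)-7,8-bis(benzyloxy)-2-[3,4-bis(benzyloxy)phenyl]chromane-3,4-diol
Product: 17 isomelacacidin, (2R,3R,4S)-2-(3,4-dihydroxyphenyl)chromane-3,4,7,8-tetrol
Conditions: H2 (1 atm), Pd(OH)2/C, EtOAc/MeOH 1:1, 25 °C, neutral, stopped at 4 equiv H2 uptake; handled under N2
Reagents that add atoms: none
Why: Hydrogenolysis of the four aryl benzyl ethers, which are cleaved much faster than the secondary benzylic 4-OH under neutral conditions; no stereocentre is touched.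

**Step 8**
Reactants: 17 isomelacacidin (two molecules)
Product: 19 target dimer (2R,3R,4S)-2-(3,4-dihydroxyphenyl)-4-[(2R,3R,4S)-2-(3,4-dihydroxyphenyl)-3,4,7,8-tetrahydroxychroman-6-yl]chromane-3,7,8-triol, via quinone methide 18 (not isolated)
Conditions: 0.1 M aq. HCl, 40 °C, N2, stopped near 40% conversion; Sephadex LH-20 (EtOH), 17 recovered
Reagents that add atoms: none
Why: Biomimetic acid-catalysed Friedel–Crafts-type self-condensation of a flavan-3,4-diol, in which loss of the 4-OH gives quinone methide 18 (C4 cation stabilised by 7-OH) and C6 of a second molecule (ortho to 7-OH, para to O1) attacks it trans to the 3-OH, setting the upper C4 as (S); the lower unit keeps its 3,4-trans diol, which is also the form returned by water capture under these conditions.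

**Compound list**
1 | 2,3,4-trihydroxybenzaldehyde | O=Cc1ccc(O)c(O)c1O | starting material
2 | 4-(benzyloxy)-2,3-dihydroxybenzaldehyde (not isolated) | O=Cc1ccc(OCc2ccccc2)c(O)c1O | intermediate
3 | 3,4-bis(benzyloxy)-2-hydroxybenzaldehyde | O=Cc1ccc(OCc2ccccc2)c(OCc2ccccc2)c1O | intermediate
4 | 3,4-bis(benzyloxy)benzaldehyde | O=Cc1ccc(OCc2ccccc2)c(OCc2ccccc2)c1 | starting material
5 | nitromethane | C[N+](=O)[O-] | starting material
6 | rac-1-[3,4-bis(benzyloxy)phenyl]-2-nitroethanol (not isolated) | OC(C[N+](=O)[O-])c1ccc(OCc2ccccc2)c(OCc2ccccc2)c1 | intermediate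
7 | (E)-1,2-bis(benzyloxy)-4-(2-nitroethenyl)benzene | [O-][N+](=O)/C=C/c1ccc(OCc2ccccc2)c(OCc2ccccc2)c1 | intermediate
8 | rac-3,4-bis(benzyloxy)-2-{1-[3,4-bis(benzyloxy)phenyl]-2-nitroethoxy}benzaldehyde (not isolated; reacts on as its nitronate) | O=Cc1ccc(OCc2ccccc2)c(OCc2ccccc2)c1OC(C[N+](=O)[O-])c1ccc(OCc2ccccc2)c(OCc2ccccc2)c1 | intermediate
9 | 7,8-bis(benzyloxy)-2-[3,4-bis(benzyloxy)phenyl]-3-nitrochroman-4-ol, racemic diastereomer mixture (not isolated) | OC1c2ccc(OCc3ccccc3)c(OCc3ccccc3)c2OC(c2ccc(OCc3ccccc3)c(OCc3ccccc3)c2)C1[N+](=O)[O-] | intermediate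
10 | rac-7,8-bis(benzyloxy)-2-[3,4-bis(benzyloxy)phenyl]-3-nitro-2H-chromene | [O-][N+](=O)C1=Cc2ccc(OCc3ccccc3)c(OCc3ccccc3)c2OC1c1ccc(OCc2ccccc2)c(OCc2ccccc2)c1 | intermediate
11 | oxime of 13, racemic (not isolated) | ON=C1Cc2ccc(OCc3ccccc3)c(OCc3ccccc3)c2OC1c1ccc(OCc2ccccc2)c(OCc2ccccc2)c1 | intermediate
12 | 3-imine of 13, racemic (not isolated) | N=C1Cc2ccc(OCc3ccccc3)c(OCc3ccccc3)c2OC1c1ccc(OCc2ccccc2)c(OCc2ccccc2)c1 | intermediate
13 | rac-7,8-bis(benzyloxy)-2-[3,4-bis(benzyloxy)phenyl]chroman-3-one | O=C1Cc2ccc(OCc3ccccc3)c(OCc3ccccc3)c2OC1c1ccc(OCc2ccccc2)c(OCc2ccccc2)c1 | intermediate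
14 | (2R,3R)-7,8-bis(benzyloxy)-2-[3,4-bis(benzyloxy)phenyl]chroman-3-ol (2,3-cis) | O[C@@H]1Cc2ccc(OCc3ccccc3)c(OCc3ccccc3)c2O[C@@H]1c1ccc(OCc2ccccc2)c(OCc2ccccc2)c1 | intermediate
15 | (2R,3R)-C4 benzylic cation of 14 (not isolated) | O[C@@H]1[CH+]c2ccc(OCc3ccccc3)c(OCc3ccccc3)c2O[C@@H]1c1ccc(OCc2ccccc2)c(OCc2ccccc2)c1 | intermediate
16 | (2R,3R,4S)-7,8-bis(benzyloxy)-2-[3,4-bis(benzyloxy)phenyl]chromane-3,4-diol (2,3-cis-3,4-trans) | c1ccccc1COc1ccc2c(c1OCc1ccccc1)O[C@H](c1ccc(OCc3ccccc3)c(OCc3ccccc3)c1)[C@H](O)[C@H]2O | intermediate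
17 | isomelacacidin, (2R,3R,4S)-2-(3,4-dihydroxyphenyl)chromane-3,4,7,8-tetrol (2,3-cis-3,4-trans) | Oc1ccc2c(c1O)O[C@H](c1ccc(O)c(O)c1)[C@H](O)[C@H]2O | intermediate
18 | ring A para-quinone methide of 17, (2R,3R)-2-(3,4-dihydroxyphenyl)-3,8-dihydroxy-2,3-dihydrochromen-7-one (not isolated) | O[C@@H]1C=C2C=CC(=O)C(O)=C2O[C@@H]1c1ccc(O)c(O)c1 | intermediate
19 | (2R,3R,4S)-2-(3,4-dihydroxyphenyl)-4-[(2R,3R,4S)-2-(3,4-dihydroxyphenyl)-3,4,7,8-tetrahydroxychroman-6-yl]chromane-3,7,8-triol; both units 2,3-cis, upper 4-aryl trans to 3-OH, lower 3,4-trans diol | Oc1ccc([C@H]2Oc3c(ccc(O)c3O)[C@H](c3cc4c(c(O)c3O)O[C@H](c3ccc(O)c(O)c3)[C@H](O)[C@H]4O)[C@H]2O)cc1O | target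

**Totals**
Total steps: 8. Longest linear sequence: 7 (steps 2–8 from 4 and 5, or step 1 then steps 3–8 from 1).

**Three steps most likely to fail**

Step 8 (self-condensation): monomer, dimer and higher oligomers all carry both the electrophilic 4-OH and a nucleophilic ring A, so the dimer yield is limited and separation is demanding. The fallback sets out from 16 and comes back at 19. Part of 16 is converted with benzenethiol and catalytic TsOH (CH2Cl2, −20 °C) into the 4-thioether (2R,3S,4S)-7,8-bis(benzyloxy)-2-[3,4-bis(benzyloxy)phenyl]-4-(phenylsulfanyl)chroman-3-ol F5. F5 alone is then ionised with the thiophile AgOTf (CH2Cl2, −40 °C, solid NaHCO3 buffer) in the presence of 3 equiv of 16, which can only act as the nucleophile under these conditions. This gives the octa-O-benzyl ether of 19 F6, and hydrogenolysis as in step 7 gives 19.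

Step 5 (dynamic-kinetic hydrogenation): 2-arylchroman-3-ones are an untested substrate class for this catalyst, so the enantiomeric excess and the sense of induction are uncertain, and the ketone is air-sensitive under base. The fallback sets out from 13 and comes back at 14. LiBH(s-Bu)3 (THF, −78 °C) attacks anti to the 2-aryl group and gives the racemic 2,3-cis alcohol rac-cis-7,8-bis(benzyloxy)-2-[3,4-bis(benzyloxy)phenyl]chroman-3-ol F1. Esterification with (S)-naproxen (DCC, DMAP) gives two diastereomers, the (S)-naproxen ester of the (2R,3R) alcohol F2 and the (S)-naproxen ester of the (2S,3S) alcohol F3. These are separated by chromatography or crystallisation; F3 is set aside, and saponification of F2 (LiOH, THF/H2O) gives 14.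

Step 6 (DDQ oxidation): the 5-deoxy ring A is less activated than in the usual catechin cases, so attack at C2–H or over-oxidation to the 4-ketone may compete. The fallback sets out from 14 and comes back at 16. Pb(OAc)4 (benzene, 70 °C) acetoxylates C4 and gives (2R,3S,4S)-4-acetoxy-7,8-bis(benzyloxy)-2-[3,4-bis(benzyloxy)phenyl]chroman-3-ol F4. Methanolysis (K2CO3, MeOH, 0 °C) then gives 16.

**Further compounds**
F1 | step 5 | rac-cis-7,8-bis(benzyloxy)-2-[3,4-bis(benzyloxy)phenyl]chroman-3-ol (both enantiomers) | O[C@@H]1Cc2ccc(OCc3ccccc3)c(OCc3ccccc3)c2O[C@@H]1c1ccc(OCc2ccccc2)c(OCc2ccccc2)c1.O[C@H]1Cc2ccc(OCc3ccccc3)c(OCc3ccccc3)c2O[C@H]1c1ccc(OCc2ccccc2)c(OCc2ccccc2)c1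
F2 | step 5 | (2R,3R)-7,8-bis(benzyloxy)-2-[3,4-bis(benzyloxy)phenyl]chroman-3-yl (S)-2-(6-methoxynaphthalen-2-yl)propanoate | COc1ccc2cc(ccc2c1)[C@H](C)C(=O)O[C@@H]1Cc2ccc(OCc3ccccc3)c(OCc3ccccc3)c2O[C@@H]1c1ccc(OCc2ccccc2)c(OCc2ccccc2)c1
F3 | step 5 | (2S,3S)-7,8-bis(benzyloxy)-2-[3,4-bis(benzyloxy)phenyl]chroman-3-yl (S)-2-(6-methoxynaphthalen-2-yl)propanoate | COc1ccc2cc(ccc2c1)[C@H](C)C(=O)O[C@H]1Cc2ccc(OCc3ccccc3)c(OCc3ccccc3)c2O[C@H]1c1ccc(OCc2ccccc2)c(OCc2ccccc2)c1
F4 | step 6 | (2R,3S,4S)-4-acetoxy-7,8-bis(benzyloxy)-2-[3,4-bis(benzyloxy)phenyl]chroman-3-ol | c1ccccc1COc1ccc2c(c1OCc1ccccc1)O[C@H](c1ccc(OCc3ccccc3)c(OCc3ccccc3)c1)[C@H](O)[C@H]2OC(C)=O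
F5 | step 8 | (2R,3S,4S)-7,8-bis(benzyloxy)-2-[3,4-bis(benzyloxy)phenyl]-4-(phenylsulfanyl)chroman-3-ol | c1ccccc1COc1ccc2c(c1OCc1ccccc1)O[C@H](c1ccc(OCc3ccccc3)c(OCc3ccccc3)c1)[C@H](O)[C@H]2Sc1ccccc1
F6 | step 8 | octa-O-benzyl ether of 19 (all eight phenolic OH benzylated, configuration as in 19) | c5ccccc5COc1ccc([C@H]2Oc3c(ccc(OCc5ccccc5)c3OCc5ccccc5)[C@H](c3cc4c(c(OCc5ccccc5)c3OCc5ccccc5)O[C@H](c3ccc(OCc5ccccc5)c(OCc5ccccc5)c3)[C@H](O)[C@H]4O)[C@H]2O)cc1OCc5ccccc5
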